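**Retrosynthetic overview**

1. Numbering as in labdanes: ring A = C1–C5 and C10; ring B = C5–C10; C17 = formyl carbon on C8; C11–C16 = side chain on C9; C20 = methyl on C10. Enabling feature: in ring B the bonds C6–C7 and C5–C10 flank the C8–C9 bond, C8 carries only a one-carbon branch and C10 is quaternary, so ring B is the retron of a [4+2] cycloaddition between a C7=C8(O)–C9=C10 dienol ether and a C5=C6 vinyl group joined through C1–C4.
2. Endgame: CHO from C17–OH, from hydroboration of a C8=C17 alkene anti to C20, from a C8 ketone; the (Z)-enoate from Negishi coupling of a C12 alkylzinc with methyl (Z)-3-iodobut-2-enoate.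
3. C8 ketone and C12 alcohol from hydrolysis of a tricyclic enol ether, in which a temporary oxolane ring (O–C8, C9–C11–C12–O) had held the diene.
4. Key disconnection: intramolecular Diels–Alder reaction forming C6–C7 and C5–C10, so that rings B and A close together from a triene whose only stereocentre is C3.
5. Triene from 2-acetylbutyrolactone (C8–C12, C20), a zinc homoenolate equivalent (C1–C3), 1,1-dimethylallene (C4–C6; asymmetric reverse prenylation sets C3) and one CH2 (C7) by lactone methylenation. Ring order: oxolane (present from the start), rings A and B simultaneously (step 7), oxolane opened (step 8).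

Key step: step 7

Assumption: in step 4 the (R)-ligand is taken to give the (R)-carbinol; if the sense of induction proved opposite, the (S)-ligand would be used under the same conditions.

**Route**

Step 1
Reactants: 1 2-acetylbutyrolactone (3-acetyloxolan-2-one)
Product: 2 (E)-1-(2-oxooxolan-3-ylidene)ethyl trifluoromethanesulfonate (triflate oxygen trans, methyl cis to the lactone carbonyl)
Conditions: Tf2O (1.2 equiv), 25% aq. Me4NOH (1.5 equiv), toluene, 0 °C → rt
Reagents that add atoms: trifluoromethanesulfonic anhydride, O=S(=O)(OS(=O)(=O)C(F)(F)F)C(F)(F)F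
Why: Stereoselective enol triflate formation from a β-keto lactone: with the non-coordinating tetramethylammonium counter-ion the enolate oxygen should lie anti to the lactone carbonyl, so O-sulfonylation should give the (E)-triflate.

Step 2
Reactants: 2 (E)-enol triflate; 3 [2-(1,3-dioxolan-2-yl)ethyl]zinc bromide (solution in THF)
Product: 4 (E)-3-[4-(1,3-dioxolan-2-yl)butan-2-ylidene]oxolan-2-one
Conditions: Pd(PPh3)4 (5 mol%), THF, rt → 50 °C
Reagents that add atoms: none
Why: Negishi cross-coupling of a primary alkylzinc halide with an electron-poor alkenyl triflate proceeds with retention of geometry, so the new chain (C1–C3) ends up trans to the lactone carbonyl and the tetrasubstituted C9=C10 alkene should form as a single isomer.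

Step 3
Reactants: 4 acetal lactone
Product: 5 (E)-4-(2-oxooxolan-3-ylidene)pentanal
Conditions: 1 M aq. HCl, THF, rt
Reagents that add atoms: water, O
Why: Acid-catalysed acetal hydrolysis; the tetrasubstituted alkylidene lactone is inert to dilute aqueous acid.

Step 4
Reactants: 5 aldehyde; 6 3-methylbuta-1,2-diene (1,1-dimethylallene)
Product: 7 (E)-3-[(5R)-5-hydroxy-6,6-dimethyloct-7-en-2-ylidene]oxolan-2-one
Conditions: [Ir(cod)Cl]2 (2.5 mol%), (R)-SEGPHOS (5 mol%), 4-cyano-3-nitrobenzoic acid (10 mol%), Cs2CO3 (20 mol%), i-PrOH (2 equiv), toluene, 60 °C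
Reagents that add atoms: none
Why: Iridium-catalysed transfer-hydrogenative carbonyl reverse prenylation (isopropanol as terminal reductant) forms the C3–C4 bond together with the gem-dimethyl carbon and the vinyl dienophile; the chiral cyclometalated iridium complex should differentiate the aldehyde faces in a closed chair transition state to give the (R)-carbinol.

Step 5
Reactants: 7 alcohol
Product: 8 (E)-3-[(5R)-5-(tert-butyldimethylsilyloxy)-6,6-dimethyloct-7-en-2-ylidene]oxolan-2-one
Conditions: TBSOTf (1.3 equiv), 2,6-lutidine (2 equiv), CH2Cl2, −78 → 0 °C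
Reagents that add atoms: tert-butyldimethylsilyl trifluoromethanesulfonate, CC(C)(C)[Si](C)(C)OS(=O)(=O)C(F)(F)F
Why: Silylation of the hindered neopentylic secondary alcohol with the reactive silyl triflate; the bulky ether later serves as the equatorial control group of the cycloaddition.

Step 6
Reactants: 8 silyl ether lactone
Product: 9 (E)-3-[(5R)-5-(tert-butyldimethylsilyloxy)-6,6-dimethyloct-7-en-2-ylidene]-2-methylideneoxolane
Conditions: Cp2TiMe2 (2.5 equiv), toluene, pyridine (1 vol%), 70 °C, dark; filtration through basic Al2O3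
Reagents that add atoms: dimethyltitanocene Cp2TiMe2, C[Ti](C)(C1C=CC=C1)C1C=CC=C1
Why: Carbonyl methylenation of a lactone with Cp2TiMe2 (Petasis olefination, via Cp2Ti=CH2) should convert the α-alkylidene lactone into a 2-alkoxy-1,3-diene held s-cis by the oxolane ring, under non-acidic conditions that leave the silyl ether, the vinyl group and the C9=C10 geometry untouched.

Step 7
Reactants: 9 triene
Product: 10 tert-butyldimethylsilyl ether of (5aS,7R,9aR)-6,6,9a-trimethyl-1,2,4,5,5a,6,7,8,9,9a-decahydronaphtho[2,1-b]furan-7-ol (rings A/B trans-fused, C8=C9 enol ether, silyloxy group cis to the angular methyl)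
Conditions: toluene (0.005 M, degassed), BHT (0.1 equiv), Et3N (0.2 equiv), base-washed sealed tube, 180 °C
Reagents that add atoms: none
Why: Thermal, concerted but asynchronous [4+2] cycloaddition (type 1 intramolecular Diels–Alder reaction of a 1,7,9-decatriene; closest known reaction type: thermal cyclisation of 2-alkoxy- or 2-silyloxy-1,3-dienes onto unactivated terminal alkenes), in which the two unhindered CH2 termini C6 and C7 bond ahead of the congested C5–C10 pair. Ring B is closed as the cyclohexene of the cycloaddition (new bonds C6–C7 and C5–C10, C8=C9 left as the enol ether) and ring A as the six-membered ring spanned by the four-carbon tether C1–C4 in the fused mode, so both carbocycles form in one operation. The temporary oxolane ring holds the diene s-cis and, through the geometry fixed in steps 1 and 2, places the tether outside and the C20 methyl inside at C10, the arrangement required for a trans-fused transition state. C5 and C10 are created together: the trans ring fusion should result from the chair-like tether/boat-like transition state with the quaternary C4 exo (anti to C9) and H5 over the diene, because the cis-fused alternative forces C4 and its methyl groups endo over C9 and C11. The absolute configuration of both centres is relayed from C3, whose bulky silyloxy group takes the equatorial position of the chair-like tether and so selects one π-face of diene and dienophile. The step needs fused rather than bridged regiochemistry (secured by the tether length), trans rather than cis fusion (secured as described) and cycloaddition ahead of [1,5]-hydrogen shift of the inside methyl or acid-induced isomerisation of the dienol ether (secured by the locked s-cis diene, the gem-dimethyl effect at C4, high dilution, base-washed glassware and the amine additive).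

Step 8
Reactants: 10 tricyclic enol ether
Product: 11 (1S,4aS,6R,8aR)-6-(tert-butyldimethylsilyloxy)-1-(2-hydroxyethyl)-5,5,8a-trimethyloctahydronaphthalen-2(1H)-one (hydroxyethyl chain equatorial, cis to the angular methyl)
Conditions: 10% aq. oxalic acid, THF, rt
Reagents that add atoms: water, O
Why: Acid-catalysed enol ether hydrolysis opens the temporary oxolane ring to the C8 ketone and the C12 alcohol; C9 should be protonated anti to the angular methyl and, being α to the ketone, can equilibrate to the same, more stable configuration with the chain equatorial.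

Step 9
Reactants: 11 keto alcohol
Product: 12 2-[(1R,4aS,6R,8aS)-6-(tert-butyldimethylsilyloxy)-5,5,8a-trimethyl-2-methylidenedecahydronaphthalen-1-yl]ethan-1-ol
Conditions: Ph3PCH3Br (4 equiv), KOt-Bu (4 equiv), toluene, rt → 80 °C
Reagents that add atoms: methyltriphenylphosphonium bromide, C[P+](c1ccccc1)(c1ccccc1)c1ccccc1.[Br-]
Why: Wittig methylenation of the hindered ketone (excess ylide tolerates the free alcohol as its alkoxide) installs the exocyclic C8=C17 alkene without disturbing C9, which already has its preferred configuration.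

Step 10
Reactants: 12 alkenyl alcohol
Product: 13 (1R,4aS,6R,8aS)-6-(tert-butyldimethylsilyloxy)-1-(2-iodoethyl)-5,5,8a-trimethyl-2-methylidenedecahydronaphthalene
Conditions: PPh3 (1.3 equiv), I2 (1.3 equiv), imidazole (2 equiv), CH2Cl2, 0 °C → rt
Reagents that add atoms: iodine, II
Why: Appel-type iodination of the unhindered primary alcohol by SN2 displacement of the alkoxyphosphonium intermediate.

Step 11
Reactants: 14 methyl but-2-ynoate
Product: 15 methyl (Z)-3-iodobut-2-enoate
Conditions: NaI (1.6 equiv), AcOH, 110 °C
Reagents that add atoms: sodium iodide, [Na+].[I-]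
Why: Hydroiodination of the ynoate by conjugate addition of iodide and anti protonation should give the (Z)-β-iodo enoate.

Step 12
Reactants: 13 iodide; 15 methyl (Z)-3-iodobut-2-enoate
Product: 17 methyl (2Z)-5-[(1R,4aS,6R,8aS)-6-(tert-butyldimethylsilyloxy)-5,5,8a-trimethyl-2-methylidenedecahydronaphthalen-1-yl]-3-methylpent-2-enoate, via alkylzinc iodide 16 (not isolated)
Conditions: Zn dust (3 equiv, activated by 1,2-dibromoethane and Me3SiCl), LiCl (1.5 equiv), THF, 40 °C; then 15 (1.2 equiv), Pd(PPh3)4 (5 mol%), THF, rt → 40 °C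
Reagents that add atoms: zinc, [Zn] (in intermediate 16 only)
Why: Zinc insertion into the primary iodide followed by Negishi cross-coupling with the alkenyl iodide proceeds with retention of alkene geometry, so the (Z)-3-methylpent-2-enoate terminus is installed directly while the exocyclic alkene and the silyl ether stay inert.

Step 13
Reactants: 17 dienoate
Product: 19 methyl (2Z)-5-[(1R,2R,4aS,6R,8aS)-6-(tert-butyldimethylsilyloxy)-2-(hydroxymethyl)-5,5,8a-trimethyldecahydronaphthalen-1-yl]-3-methylpent-2-enoate, via B-alkyl-9-BBN adduct 18 (not isolated)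
Conditions: 9-BBN dimer (1.5 equiv B–H), THF, 0 °C → rt; then 30% H2O2, aq. NaOAc, 0 °C → rt
Reagents that add atoms: 9-borabicyclo[3.3.1]nonane, B1C2CCCC1CCC2 (boron and its ring, in intermediate 18 only); hydrogen peroxide, OO (hydroxyl oxygen)
Why: Hydroboration–oxidation: 9-BBN should add with boron at terminal C17 of the 1,1-disubstituted exocyclic alkene in preference to the trisubstituted conjugated ester and deliver hydrogen to C8 from the face anti to the axial angular methyl (equatorial attack), which sets C8 with the hydroxymethyl group axial and cis to both the C10 methyl and the C9 side chain.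

Step 14
Reactants: 19 silyl ether alcohol
Product: 20 methyl (2Z)-5-[(1R,2R,4aS,6R,8aS)-6-hydroxy-2-(hydroxymethyl)-5,5,8a-trimethyldecahydronaphthalen-1-yl]-3-methylpent-2-enoate
Conditions: 48% aq. HF, MeCN, 0 °C → rt
Reagents that add atoms: none
Why: Fluoride-mediated cleavage of the secondary silyl ether under acidic conditions that leave the enoate and its geometry unchanged.

Step 15
Reactants: 20 diol
Product: 21 methyl (2Z)-5-[(1R,2R,4aS,6R,8aS)-2-formyl-6-hydroxy-5,5,8a-trimethyldecahydronaphthalen-1-yl]-3-methylpent-2-enoate (CNP0188570.2)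
Conditions: TEMPO (10 mol%), PhI(OAc)2 (1.1 equiv), CH2Cl2, rt
Reagents that add atoms: none
Why: TEMPO/PhI(OAc)2 oxidation via the oxoammonium salt is selective for the primary over the hindered secondary alcohol and stops at the aldehyde, and the base-free medium should avoid epimerisation of the axial formyl group at C8.

**Compound list**

1 | 2-acetylbutyrolactone (3-acetyloxolan-2-one) | CC(=O)C1CCOC1=O | starting material
2 | (E)-1-(2-oxooxolan-3-ylidene)ethyl trifluoromethanesulfonate | C/C(OS(=O)(=O)C(F)(F)F)=C1/CCOC1=O | intermediate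
3 | [2-(1,3-dioxolan-2-yl)ethyl]zinc bromide | Br[Zn]CCC1OCCO1 | starting material
4 | (E)-3-[4-(1,3-dioxolan-2-yl)butan-2-ylidene]oxolan-2-one | C/C(CCC1OCCO1)=C2/CCOC2=O | intermediate
5 | (E)-4-(2-oxooxolan-3-ylidene)pentanal | C/C(CCC=O)=C1/CCOC1=O | intermediate
6 | 3-methylbuta-1,2-diene | CC(C)=C=C | starting material
7 | (E)-3-[(5R)-5-hydroxy-6,6-dimethyloct-7-en-2-ylidene]oxolan-2-one | C/C(CC[C@@H](O)C(C)(C)C=C)=C1/CCOC1=O | intermediate
8 | (E)-3-[(5R)-5-(tert-butyldimethylsilyloxy)-6,6-dimethyloct-7-en-2-ylidene]oxolan-2-one | C/C(CC[C@@H](O[Si](C)(C)C(C)(C)C)C(C)(C)C=C)=C1/CCOC1=O | intermediate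
9 | (E)-3-[(5R)-5-(tert-butyldimethylsilyloxy)-6,6-dimethyloct-7-en-2-ylidene]-2-methylideneoxolane | C/C(CC[C@@H](O[Si](C)(C)C(C)(C)C)C(C)(C)C=C)=C1/CCOC1=C | intermediate
10 | tert-butyldimethylsilyl ether of (5aS,7R,9aR)-6,6,9a-trimethyl-1,2,4,5,5a,6,7,8,9,9a-decahydronaphtho[2,1-b]furan-7-ol | C1CC2=C(O1)CC[C@@H]3C(C)(C)[C@H](O[Si](C)(C)C(C)(C)C)CC[C@@]23C | intermediate
11 | (1S,4aS,6R,8aR)-6-(tert-butyldimethylsilyloxy)-1-(2-hydroxyethyl)-5,5,8a-trimethyloctahydronaphthalen-2(1H)-one | OCC[C@@H]1C(=O)CC[C@@H]2C(C)(C)[C@H](O[Si](C)(C)C(C)(C)C)CC[C@@]12C | intermediate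
12 | 2-[(1R,4aS,6R,8aS)-6-(tert-butyldimethylsilyloxy)-5,5,8a-trimethyl-2-methylidenedecahydronaphthalen-1-yl]ethan-1-ol | OCC[C@@H]1C(=C)CC[C@@H]2C(C)(C)[C@H](O[Si](C)(C)C(C)(C)C)CC[C@@]12C | intermediate
13 | (1R,4aS,6R,8aS)-6-(tert-butyldimethylsilyloxy)-1-(2-iodoethyl)-5,5,8a-trimethyl-2-methylidenedecahydronaphthalene | ICC[C@@H]1C(=C)CC[C@@H]2C(C)(C)[C@H](O[Si](C)(C)C(C)(C)C)CC[C@@]12C | intermediate
14 | methyl but-2-ynoate | CC#CC(=O)OC | starting material
15 | methyl (Z)-3-iodobut-2-enoate | COC(=O)/C=C(/C)I | intermediate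
16 | {2-[(1R,4aS,6R,8aS)-6-(tert-butyldimethylsilyloxy)-5,5,8a-trimethyl-2-methylidenedecahydronaphthalen-1-yl]ethyl}zinc iodide | I[Zn]CC[C@@H]1C(=C)CC[C@@H]2C(C)(C)[C@H](O[Si](C)(C)C(C)(C)C)CC[C@@]12C | intermediate (not isolated)
17 | methyl (2Z)-5-[(1R,4aS,6R,8aS)-6-(tert-butyldimethylsilyloxy)-5,5,8a-trimethyl-2-methylidenedecahydronaphthalen-1-yl]-3-methylpent-2-enoate | COC(=O)/C=C(/C)CC[C@@H]1C(=C)CC[C@@H]2C(C)(C)[C@H](O[Si](C)(C)C(C)(C)C)CC[C@@]12C | intermediate
18 | methyl (2Z)-5-[(1R,2R,4aS,6R,8aS)-2-[(9-borabicyclo[3.3.1]nonan-9-yl)methyl]-6-(tert-butyldimethylsilyloxy)-5,5,8a-trimethyldecahydronaphthalen-1-yl]-3-methylpent-2-enoate | COC(=O)/C=C(/C)CC[C@@H]1[C@H](CB3C4CCCC3CCC4)CC[C@@H]2C(C)(C)[C@H](O[Si](C)(C)C(C)(C)C)CC[C@@]12C | intermediate (not isolated)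
19 | methyl (2Z)-5-[(1R,2R,4aS,6R,8aS)-6-(tert-butyldimethylsilyloxy)-2-(hydroxymethyl)-5,5,8a-trimethyldecahydronaphthalen-1-yl]-3-methylpent-2-enoate | COC(=O)/C=C(/C)CC[C@@H]1[C@H](CO)CC[C@@H]2C(C)(C)[C@H](O[Si](C)(C)C(C)(C)C)CC[C@@]12C | intermediate
20 | methyl (2Z)-5-[(1R,2R,4aS,6R,8aS)-6-hydroxy-2-(hydroxymethyl)-5,5,8a-trimethyldecahydronaphthalen-1-yl]-3-methylpent-2-enoate | COC(=O)/C=C(/C)CC[C@@H]1[C@H](CO)CC[C@@H]2C(C)(C)[C@H](O)CC[C@@]12C | intermediate
21 | methyl (2Z)-5-[(1R,2R,4aS,6R,8aS)-2-formyl-6-hydroxy-5,5,8a-trimethyldecahydronaphthalen-1-yl]-3-methylpent-2-enoate | COC(=O)/C=C(/C)CC[C@@H]1[C@H](C=O)CC[C@@H]2C(C)(C)[C@H](O)CC[C@@]12C | target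

Total step count: 15. Longest linear sequence: 14 steps (steps 1–10 and 12–15; step 11 prepares coupling partner 15).

**Steps most likely to fail**

Step 7. The cycloaddition of the unactivated, neopentylic vinyl group onto a diene with a fully substituted terminus may be too slow at temperatures where [1,5]-hydrogen shift of the inside methyl or isomerisation of the dienol ether takes over. Discrimination between trans and cis fusion, and between the two π-faces (the equatorial preference of the C3 silyloxy group next to the gem-dimethyl carbon is modest), may also be incomplete. The fallback sets out from 8 and returns at 10, and activates the dienophile with a removable sulfonyl group. Oxidative cleavage of the vinyl group of 8 (OsO4 2 mol%, NaIO4, 2,6-lutidine, dioxane/H2O, rt) should give the aldehyde F1. Horner–Wadsworth–Emmons olefination with diethyl [(phenylsulfonyl)methyl]phosphonate (NaH, THF, 0 °C → rt) should give the (E)-vinyl sulfone F2, and methylenation with Cp2TiMe2 (toluene, 70 °C) the sulfonyl dienol ether F3. The intramolecular Diels–Alder reaction of this activated triene should run near 110–130 °C (toluene, BHT, Et3N); the endo preference of the (E)-sulfonyl group reinforces the trans-fused transition state and should give the sulfonyl cycloadduct F4. Reductive desulfonylation (Na(Hg), Na2HPO4, MeOH/THF, −20 °C) then gives 10.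

Step 6. Methylenation of the hindered, conjugated lactone carbonyl may be incomplete, and the acid-labile dienol ether may isomerise during prolonged heating with titanium residues. The fallback sets out from 8 and returns at 9, and builds the same enol ether by alkyne hydroalkoxylation instead of carbene transfer. Reduction of 8 (i-Bu2AlH, CH2Cl2, −78 °C) should give the lactol F5. Seyferth–Gilbert homologation with dimethyl (1-diazo-2-oxopropyl)phosphonate (K2CO3, MeOH, rt) should give the enynol F6. A 5-exo-dig cycloisomerisation (Ag2CO3 10 mol%, benzene, 80 °C) then adds the C12 hydroxyl to the alkyne and gives 9.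

Step 13. Discrimination between the exocyclic alkene and the conjugated ester may be incomplete, and facial selectivity may erode if the hindered alkene needs forcing conditions. The fallback sets out from 13 and returns at 20, and sets C8 before the ester is present. Hydroboration of 13 with 9-BBN (THF, rt) should give the alkylborane F7 and, after H2O2/aq. NaOAc, the iodo alcohol F8. Silylation (Et3SiCl, imidazole, CH2Cl2) should give the triethylsilyl ether F9. Zinc insertion (Zn dust, LiCl, THF) to the alkylzinc iodide F10 and Negishi coupling with 15 (Pd(PPh3)4) should give the bis-silyl ether F11. 48% aq. HF in MeCN removes both silyl groups and gives 20.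

**Further compounds**

F1 | step 7 | (3R)-3-(tert-butyldimethylsilyloxy)-2,2-dimethyl-6-[(E)-2-oxooxolan-3-ylidene]heptanal | C/C(CC[C@@H](O[Si](C)(C)C(C)(C)C)C(C)(C)C=O)=C1/CCOC1=O
F2 | step 7 | (E)-vinyl sulfone: compound 8 with the vinyl terminus carrying a trans phenylsulfonyl group | C/C(CC[C@@H](O[Si](C)(C)C(C)(C)C)C(C)(C)/C=C/S(=O)(=O)c1ccccc1)=C2/CCOC2=O
F3 | step 7 | sulfonyl dienol ether: compound 9 with the vinyl terminus carrying a trans phenylsulfonyl group | C/C(CC[C@@H](O[Si](C)(C)C(C)(C)C)C(C)(C)/C=C/S(=O)(=O)c1ccccc1)=C2/CCOC2=C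
F4 | step 7 | sulfonyl cycloadduct: compound 10 bearing a phenylsulfonyl group at C6 (position 5), cis to the ring-fusion hydrogen at C5 | C1CC2=C(O1)C[C@@H](S(=O)(=O)c4ccccc4)[C@@H]3C(C)(C)[C@H](O[Si](C)(C)C(C)(C)C)CC[C@@]23C
F5 | step 6 | lactol: (E)-3-[(5R)-5-(tert-butyldimethylsilyloxy)-6,6-dimethyloct-7-en-2-ylidene]oxolan-2-ol (anomeric mixture) | C/C(CC[C@@H](O[Si](C)(C)C(C)(C)C)C(C)(C)C=C)=C1/CCOC1O
F6 | step 6 | (3E,7R)-7-(tert-butyldimethylsilyloxy)-3-ethynyl-4,8,8-trimethyldeca-3,9-dien-1-ol | C/C(CC[C@@H](O[Si](C)(C)C(C)(C)C)C(C)(C)C=C)=C(/CCO)C#C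
F7 | step 13 | alkylborane: iodide 13 with 9-borabicyclo[3.3.1]nonan-9-yl added at C17 and hydrogen at C8 anti to the angular methyl | ICC[C@@H]1[C@H](CB3C4CCCC3CCC4)CC[C@@H]2C(C)(C)[C@H](O[Si](C)(C)C(C)(C)C)CC[C@@]12C
F8 | step 13 | iodo alcohol: [(1R,2R,4aS,6R,8aS)-6-(tert-butyldimethylsilyloxy)-1-(2-iodoethyl)-5,5,8a-trimethyldecahydronaphthalen-2-yl]methanol | ICC[C@@H]1[C@H](CO)CC[C@@H]2C(C)(C)[C@H](O[Si](C)(C)C(C)(C)C)CC[C@@]12C
F9 | step 13 | triethylsilyl ether of F8 | ICC[C@@H]1[C@H](CO[Si](CC)(CC)CC)CC[C@@H]2C(C)(C)[C@H](O[Si](C)(C)C(C)(C)C)CC[C@@]12C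
F10 | step 13 | alkylzinc iodide from F9 | I[Zn]CC[C@@H]1[C@H](CO[Si](CC)(CC)CC)CC[C@@H]2C(C)(C)[C@H](O[Si](C)(C)C(C)(C)C)CC[C@@]12C
F11 | step 13 | bis-silyl ether: compound 19 with the C17 hydroxyl as its triethylsilyl ether | COC(=O)/C=C(/C)CC[C@@H]1[C@H](CO[Si](CC)(CC)CC)CC[C@@H]2C(C)(C)[C@H](O[Si](C)(C)C(C)(C)C)CC[C@@]12C
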